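The data are simulated for an exercise, and the scatter is random.

Count the activator.

| flask | substrate | activator | remark | time |
|---|---|---|---|---|
| Tuesday's | 0.0020 M | 2.2 mM | run made earlier |  |
| Monday's | 0.0020 M | 1.5 mM | run made earlier |  |
| Sunday's | 0.0020 M | 3.3 mM | run made earlier |  |
| amber | 0.0020 M (fed, over 5.0 min) | 2.20 mM | all else is in the flask from the start; the feed brings no volume worth counting | 6.0 min |
| red | 0.0020 M | 2.20 mM (fed, over 5.0 min) | all else is in the flask from the start; the feed brings no volume worth counting | 6.0 min |
| green | 0.0020 M | 2.20 mM | everything together at the start | 6.0 min |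

- Tuesday's (time / min: ring / %, substrate / %): 0.500: 18, 48; 0.667: 28, 42; 1.00: 40, 30; 1.50: 49, 21; 2.50: 69, 11; 4.00: 75, 8; 6.00: 80, 1
- Monday's (time / min: ring / %, substrate / %): 1.00: 32, 41; 2.00: 48, 27; 3.00: 55, 18; 4.00: 60, 17; 5.00: 62, 10; 6.00: 68, 11; 8.00: 67, 8
- Sunday's (time / min: ring / %, substrate / %): 1.00: 45, 17; 2.00: 77, 7; 3.00: 87, 1; 4.00: 88, 3; 5.00: 91, 0; 6.00: 88, 0; 8.00: 92, 0

(scatter of a reading: 2 percentage points)

- a reading or a percentage of ring counts all its forms, free or not

- the flask with the highest amount of ring, in percent of the substrate charged ("all alike" if they lie within 1.5 percentage points) (amber / red / green / all alike)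
- final ring, as a percentage of the substrate charged, in amber
- final ring, as a percentage of the substrate charged, in red
- final ring, as a percentage of the substrate charged, in green

Test first what each given number is worth. The substrate charge stands at 0.0020 M throughout the runs, so they cannot test it. The clock: Tuesday's ring climbs from 75% at 4.00 min to 80% at 6.00 min. The activator charge: at 6.00 min, Monday's ring reads 68% with 1.5 mM, against Tuesday's 80% with 2.2 mM, a step larger than the clock's. So hold the activator first.

Define the activator budget, b = 1.10 for green and for red once fed: activator charged per substrate charged, in equivalents, counting one activator per ring. Monday's b is 0.750, with activator the limiting reagent, and Monday's ring reads 67% at 8.00 min. Red has received Monday's charge at 3.41 min, which leaves 2.59 min. The Monday's reading nearest that span, at 3.00 min, is 55%, and I take that as my rough figure for red. Green repeats Tuesday, near 80%.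

The forecast names green, with amber 67%, red 72% and green 79%. Of red it argues “so dimer loss is worst”. Its red stands above mine.

The flasks give green as highest: amber 69.6%, red 59.2%, green 81.1%.

    substrate + activator → activated form (k = 11.0 /M/s)
    activated form → ring (k = 0.0310 /s)
    substrate + activated form → open dimer (k = 0.560 /M/s)
    crystals ⇌ ring, rate k4*(cs4 - [ring]) while solid is left; crystals form when [ring] > cs4 (solubility = 0.660 mM, k = 1.40 /s)
    substrate ⇌ dormant form (K = 1.30, k = 0.00390 /s)

Red lies 13 percentage points under the forecast. Spend the budget on red: 42% of its activator remains, so activator worth 63.8% of the substrate charge is spent, of which ring takes 59.2%, activated form 3.55% and open dimer, with one activator on two substrates, 0.746%. Now take the neighbouring red flask with 5.5 × 10⁻⁴ M of activator, less than the substrate. Its b is 0.275, and 19.8% of its activator remains, so 22.0% is spent. There activated form takes 1.68%, open dimer 0.366% and ring 20.0%.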